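**Retrosynthetic overview**

- The strategy rests on ring B: C3' and C4' carry adjacent methoxyls and C1' carries one carbon substituent (C2 of ring C), so C2'–C5' map onto 2,3-dimethoxybuta-1,3-diene and C1'/C6' onto a terminal alkyne.
- Target 15 ⇐ benzyl ether 14 (hydrogenolysis) ⇐ 1,4-cyclohexadiene 13 (DDQ) ⇐ 2-ethynylchromone 11 + diene 12 (Diels–Alder forming C1'–C2' and C5'–C6').
- 11 ⇐ aldehyde 10 (Ohira–Bestmann) ⇐ alcohol 9 ⇐ chromone ester 8 ⇐ hydroxyacetophenone 5 + diethyl oxalate 6 (Claisen condensation and cyclodehydration close ring C).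
- 5 ⇐ acetosyringone 1, whose free hydroxyl becomes the differentiated C7 oxygen; the oxygens that become O1 and the C5 methoxyl are added by dibromination and methoxylation, and one is unmasked by chelation-controlled demethylation.
- Ring order: ring A purchased, ring C in step 5, ring B in step 9 (aromatized in step 10).

Key step: step 9

Remark: flavone numbering is used (ring A C5–C8, ring C O1–C4, ring B primed); no compound in the route has a stereocentre; adduct 13 is an acid-labile bis-enol ether and is carried into step 10 as the crude concentrate.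

**Route**

Step 1
Reactants: 1 acetosyringone
Product: 2 1-[4-(benzyloxy)-3,5-dimethoxyphenyl]ethan-1-one
Conditions: BnBr, K2CO3, DMF, 60 °C
Reagents that add atoms: benzyl bromide, BrCc1ccccc1
Why: Williamson etherification of the only phenol should protect the future C7 oxygen as a benzyl ether that can be removed by hydrogenolysis at the end.

Step 2
Reactants: 2 1-[4-(benzyloxy)-3,5-dimethoxyphenyl]ethan-1-one
Product: 3 1-[4-(benzyloxy)-2,6-dibromo-3,5-dimethoxyphenyl]ethan-1-one
Conditions: NBS (2.2 equiv), MeCN, rt, dark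
Reagents that add atoms: N-bromosuccinimide, O=C1CCC(=O)N1Br
Why: Electrophilic aromatic bromination should take the only two free ring positions, each ortho to one methoxyl and para to the other, and the polar non-radical medium favours ring over side-chain bromination.

Step 3
Reactants: 3 1-[4-(benzyloxy)-2,6-dibromo-3,5-dimethoxyphenyl]ethan-1-one
Product: 4 1-[4-(benzyloxy)-2,3,5,6-tetramethoxyphenyl]ethan-1-one
Conditions: NaOMe (excess), CuBr (cat.), MeOH–DMF, 110 °C
Reagents that add atoms: sodium methoxide, [Na+].[O-]C
Why: Ullmann-type copper-catalysed methoxylation of aryl bromides, assisted by the ortho acetyl group, should replace both bromines, while the doubly ortho-substituted ketone is too hindered for aldol self-condensation.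

Step 4
Reactants: 4 1-[4-(benzyloxy)-2,3,5,6-tetramethoxyphenyl]ethan-1-one
Product: 5 1-[4-(benzyloxy)-2-hydroxy-3,5,6-trimethoxyphenyl]ethan-1-one
Conditions: MgI2·OEt2 (1.5 equiv), toluene–Et2O, 80 °C; then 1 M HCl
Reagents that add atoms: none
Why: Chelation-controlled ether cleavage should remove one of the two equivalent ortho methyl groups by SN2 attack of iodide on the magnesium-bound methoxyl, after which the magnesium phenoxide chelate protects the second one and the non-chelating benzyl ether and remote methoxyls are untouched.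

Step 5
Reactants: 5 1-[4-(benzyloxy)-2-hydroxy-3,5,6-trimethoxyphenyl]ethan-1-one, 6 diethyl oxalate
Product: 8 ethyl 7-(benzyloxy)-5,6,8-trimethoxy-4-oxo-4H-chromene-2-carboxylate, via diketo ester 7 (not isolated)
Conditions: NaOEt (3 equiv), 6 (3 equiv), EtOH, reflux; then conc. HCl, EtOH, reflux
Reagents that add atoms: none
Why: Crossed Claisen condensation of the methyl ketone enolate with non-enolisable diethyl oxalate followed by acid-catalysed cyclodehydration (phenol onto the 2-keto group, loss of water) is the classical chromone-2-carboxylate synthesis and closes ring C.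

Step 6
Reactants: 8 ethyl 7-(benzyloxy)-5,6,8-trimethoxy-4-oxo-4H-chromene-2-carboxylate
Product: 9 7-(benzyloxy)-2-(hydroxymethyl)-5,6,8-trimethoxy-4H-chromen-4-one
Conditions: NaBH4, EtOH–THF, 0 °C
Reagents that add atoms: none
Why: Borohydride reduction should take the C2 ester, which is activated by the electron-poor pyranone and the adjacent ring oxygen, while the C4 carbonyl is a vinylogous ester further deactivated by the C5 methoxyl.

Step 7
Reactants: 9 7-(benzyloxy)-2-(hydroxymethyl)-5,6,8-trimethoxy-4H-chromen-4-one
Product: 10 7-(benzyloxy)-5,6,8-trimethoxy-4-oxo-4H-chromene-2-carbaldehyde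
Conditions: Dess–Martin periodinane, CH2Cl2, rt
Reagents that add atoms: none
Why: Dess–Martin oxidation should convert the primary allylic-type alcohol to the aldehyde without over-oxidation and without touching the electron-rich ring A.

Step 8
Reactants: 10 7-(benzyloxy)-5,6,8-trimethoxy-4-oxo-4H-chromene-2-carbaldehyde
Product: 11 7-(benzyloxy)-2-ethynyl-5,6,8-trimethoxy-4H-chromen-4-one
Conditions: dimethyl (1-diazo-2-oxopropyl)phosphonate, K2CO3, MeOH, 0 °C to rt
Reagents that add atoms: dimethyl (1-diazo-2-oxopropyl)phosphonate, COP(=O)(OC)C(=[N+]=[N-])C(C)=O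
Why: In the Ohira–Bestmann variant of the Seyferth–Gilbert homologation, methanolysis of the reagent gives the dimethyl (diazomethyl)phosphonate anion, which should add to the non-enolisable aldehyde, lose phosphate and nitrogen, and give the terminal alkyne by 1,2-hydrogen shift of the alkylidene carbene.

Step 9
Reactants: 11 7-(benzyloxy)-2-ethynyl-5,6,8-trimethoxy-4H-chromen-4-one, 12 2,3-dimethoxybuta-1,3-diene
Product: 13 7-(benzyloxy)-2-(4,5-dimethoxycyclohexa-1,4-dien-1-yl)-5,6,8-trimethoxy-4H-chromen-4-one
Conditions: 12 (5 equiv), BHT (cat.), toluene, sealed tube, 150 °C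
Reagents that add atoms: none
Why: A thermal, concerted, normal-electron-demand (4+2) cycloaddition is expected, in which the HOMO of the electron-rich diene 12 meets the LUMO of the alkyne of 11, lowered by conjugation through C2=C3 to the C4 carbonyl and by the inductive pull of O1. The closest known reaction type is the Diels–Alder addition of ynones and propiolates to 2,3-dialkoxybutadienes, and exocyclic unsaturation at C2 of a chromone, as in 2-styrylchromones, is a known dienophile site. Ring B is closed by intermolecular annulation, the two σ bonds C1'–C2' and C5'–C6' forming in one suprafacial step to give a 1,4-cyclohexadiene in which the alkyne supplies C1' and C6' and the diene C2' to C5'. No stereocentre is created, and the twofold symmetry of 12 removes any regiochemical question, so the methoxyls must sit at C3' and C4'. The selectivity needed is reaction at the terminal alkyne and not at C2=C3, which is secured because C2=C3 is trisubstituted, donor-substituted by O1 and part of the aromatic pyranone, and mono-addition is secured because the adduct has no activated alkyne left. Excess diene, a radical inhibitor and acid-free glassware should keep the diene and the bis-enol ether product intact.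

Step 10
Reactants: 13 7-(benzyloxy)-2-(4,5-dimethoxycyclohexa-1,4-dien-1-yl)-5,6,8-trimethoxy-4H-chromen-4-one
Product: 14 7-(benzyloxy)-2-(3,4-dimethoxyphenyl)-5,6,8-trimethoxy-4H-chromen-4-one
Conditions: DDQ (1.1 equiv), toluene, rt
Reagents that add atoms: none
Why: Quinone dehydrogenation should proceed by hydride abstraction from a doubly allylic CH2 next to an enol ether and proton loss from the other CH2, driven by aromatization of ring B, under conditions that leave a benzyl aryl ether alone.

Step 11
Reactants: 14 7-(benzyloxy)-2-(3,4-dimethoxyphenyl)-5,6,8-trimethoxy-4H-chromen-4-one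
Product: 15 2-(3,4-dimethoxyphenyl)-7-hydroxy-5,6,8-trimethoxy-4H-chromen-4-one
Conditions: H2 (1 atm), 10% Pd/C, EtOAc–MeOH, rt
Reagents that add atoms: none
Why: Catalytic hydrogenolysis should cleave the benzyl aryl ether, while the flavone C2=C3 bond and the aryl methyl ethers are inert at ambient pressure and temperature.

**Compound list**

1 | acetosyringone, 1-(4-hydroxy-3,5-dimethoxyphenyl)ethan-1-one | CC(=O)c1cc(OC)c(O)c(OC)c1 | starting material
2 | 1-[4-(benzyloxy)-3,5-dimethoxyphenyl]ethan-1-one | CC(=O)c1cc(OC)c(OCc2ccccc2)c(OC)c1 | intermediate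
3 | 1-[4-(benzyloxy)-2,6-dibromo-3,5-dimethoxyphenyl]ethan-1-one | CC(=O)c1c(Br)c(OC)c(OCc2ccccc2)c(OC)c1Br | intermediate
4 | 1-[4-(benzyloxy)-2,3,5,6-tetramethoxyphenyl]ethan-1-one | CC(=O)c1c(OC)c(OC)c(OCc2ccccc2)c(OC)c1OC | intermediate
5 | 1-[4-(benzyloxy)-2-hydroxy-3,5,6-trimethoxyphenyl]ethan-1-one | CC(=O)c1c(O)c(OC)c(OCc2ccccc2)c(OC)c1OC | intermediate
6 | diethyl oxalate | CCOC(=O)C(=O)OCC | starting material
7 | ethyl 4-[4-(benzyloxy)-2-hydroxy-3,5,6-trimethoxyphenyl]-2,4-dioxobutanoate (not isolated) | CCOC(=O)C(=O)CC(=O)c1c(O)c(OC)c(OCc2ccccc2)c(OC)c1OC | intermediate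
8 | ethyl 7-(benzyloxy)-5,6,8-trimethoxy-4-oxo-4H-chromene-2-carboxylate | CCOC(=O)c1cc(=O)c2c(OC)c(OC)c(OCc3ccccc3)c(OC)c2o1 | intermediate
9 | 7-(benzyloxy)-2-(hydroxymethyl)-5,6,8-trimethoxy-4H-chromen-4-one | OCc1cc(=O)c2c(OC)c(OC)c(OCc3ccccc3)c(OC)c2o1 | intermediate
10 | 7-(benzyloxy)-5,6,8-trimethoxy-4-oxo-4H-chromene-2-carbaldehyde | O=Cc1cc(=O)c2c(OC)c(OC)c(OCc3ccccc3)c(OC)c2o1 | intermediate
11 | 7-(benzyloxy)-2-ethynyl-5,6,8-trimethoxy-4H-chromen-4-one | C#Cc1cc(=O)c2c(OC)c(OC)c(OCc3ccccc3)c(OC)c2o1 | intermediate
12 | 2,3-dimethoxybuta-1,3-diene | C=C(OC)C(OC)=C | starting material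
13 | 7-(benzyloxy)-2-(4,5-dimethoxycyclohexa-1,4-dien-1-yl)-5,6,8-trimethoxy-4H-chromen-4-one | COC1=C(OC)CC(c2cc(=O)c3c(OC)c(OC)c(OCc4ccccc4)c(OC)c3o2)=CC1 | intermediate
14 | 7-(benzyloxy)-2-(3,4-dimethoxyphenyl)-5,6,8-trimethoxy-4H-chromen-4-one | COc1ccc(-c2cc(=O)c3c(OC)c(OC)c(OCc4ccccc4)c(OC)c3o2)cc1OC | intermediate
15 | 2-(3,4-dimethoxyphenyl)-7-hydroxy-5,6,8-trimethoxy-4H-chromen-4-one | COc1ccc(-c2cc(=O)c3c(OC)c(OC)c(O)c(OC)c3o2)cc1OC | target

**Step count**

Total step count: 11. Longest linear sequence: 11 steps (1 to 15).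

**Steps most likely to fail**

Step 9. The alkyne is activated only vinylogously, so cycloaddition may be slower than thermal polymerisation or decomposition of the diene, and forcing conditions could bring in addition across C2=C3. The fallback gives up the cycloaddition and attaches ring B preformed by a Baker–Venkataraman sequence, setting out from 5 and returning at 14. Phenol 5 would be acylated with 3,4-dimethoxybenzoyl chloride (pyridine, DMAP) to 2-acetyl-5-(benzyloxy)-3,4,6-trimethoxyphenyl 3,4-dimethoxybenzoate F1. Base-induced O-to-C acyl migration (KOH, pyridine, 50 °C) would give 1-[4-(benzyloxy)-2-hydroxy-3,5,6-trimethoxyphenyl]-3-(3,4-dimethoxyphenyl)propane-1,3-dione F2, and cyclodehydration (p-TsOH, toluene, reflux) would give 14.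

Step 8. Methoxide may add in conjugate fashion to the newly formed acceptor-conjugated alkyne, or open the pyranone at C2, before the homologation is complete. The fallback avoids methanolic base, setting out from 10 and returning at 11. Ramirez olefination (CBr4, PPh3, CH2Cl2, 0 °C) would give 7-(benzyloxy)-2-(2,2-dibromovinyl)-5,6,8-trimethoxy-4H-chromen-4-one F3. Selective hydrogenolysis of the bromine trans to the chromone (Bu3SnH, Pd(PPh3)4, a zerovalent palladium catalyst, toluene, rt) would give 7-(benzyloxy)-2-[(Z)-2-bromovinyl]-5,6,8-trimethoxy-4H-chromen-4-one F4, and anti-elimination of HBr with DBU (THF, rt) would give 11.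

Step 3. The double substitution at two hindered positions flanking an enolisable acetyl group may be eroded by hydrodebromination and by base-mediated condensation at the methyl ketone. The fallback installs free hydroxyls and methylates once, setting out from 3 and returning at 5, so that 4 and step 4 are bypassed. Palladium-catalysed hydroxylation of both C–Br bonds (KOH, Pd2(dba)3, tBuXPhos, 1,4-dioxane–H2O, 100 °C) would give 1-[4-(benzyloxy)-2,6-dihydroxy-3,5-dimethoxyphenyl]ethan-1-one F5. Mono-O-methylation (MeI, 1 equiv, K2CO3, acetone) would then give 5, since the two hydroxyls are equivalent and the remaining one is held in a hydrogen bond to the carbonyl.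

**Further compounds**

F1 | step 9 | 2-acetyl-5-(benzyloxy)-3,4,6-trimethoxyphenyl 3,4-dimethoxybenzoate | CC(=O)c1c(OC(=O)c2ccc(OC)c(OC)c2)c(OC)c(OCc2ccccc2)c(OC)c1OC
F2 | step 9 | 1-[4-(benzyloxy)-2-hydroxy-3,5,6-trimethoxyphenyl]-3-(3,4-dimethoxyphenyl)propane-1,3-dione | COc1ccc(C(=O)CC(=O)c2c(O)c(OC)c(OCc3ccccc3)c(OC)c2OC)cc1OC
F3 | step 8 | 7-(benzyloxy)-2-(2,2-dibromovinyl)-5,6,8-trimethoxy-4H-chromen-4-one | BrC(Br)=Cc1cc(=O)c2c(OC)c(OC)c(OCc3ccccc3)c(OC)c2o1
F4 | step 8 | 7-(benzyloxy)-2-[(Z)-2-bromovinyl]-5,6,8-trimethoxy-4H-chromen-4-one | Br/C=C\c1cc(=O)c2c(OC)c(OC)c(OCc3ccccc3)c(OC)c2o1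
F5 | step 3 | 1-[4-(benzyloxy)-2,6-dihydroxy-3,5-dimethoxyphenyl]ethan-1-one | CC(=O)c1c(O)c(OC)c(OCc2ccccc2)c(OC)c1O
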